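**Retrosynthetic overview**

- The target is (2R,4'R,8'S)-α-tocomonoenol. The last C–C disconnection is C2'–C3' (alkyl–alkyl Suzuki–Miyaura coupling), giving a (2S)-2-vinylchroman acetate and a C14 iodide that carries both methyl stereocentres and the isopropenyl end.
- Key disconnection: C4–C4a and O1–C2 of the vinylchroman are cut together, back to 4-acetoxy-2-iodo-3,5,6-trimethylphenol and achiral 3-methylpenta-1,4-diene. One catalytic operation does arylpalladation, palladium chain walk and enantioselective allylic etherification.
- Enabling feature: O1 and C4a sit on neighbouring ring carbons (C8a, C4a) of the benzene ring, and C2 is a fully substituted O-bearing carbon whose C1'–C2' arm can be read as a vinyl group. C4–C3–C2(CH3)–C1'=C2' is therefore the skeleton of a skipped diene, and C2 is the substituted terminus of a π-allyl unit.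
- Rings: the benzene ring comes from trimethylhydroquinone; the dihydropyran ring is the only ring made (step 4).
- Side chain: (R)-citronellyl bromide (C8'), (S)-3-bromo-2-methylpropan-1-ol (C4') and isopropenylmagnesium bromide. After the isopropenyl group is in place, no acid, hydrogen or oxidant is used.

Key step: step 4

Remark (CIP): the terminal C=C raises the priority of the C9' branch, so the 8' centre is S by the CIP rules although all three centres have the spatial arrangement of natural (R,R,R)-α-tocopherol.
Remark (ligand): the enantiomer of the ligand that delivers the (2S)-vinylchroman is used in step 4.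

Step 1
Reactants: 1 2,3,5-trimethylbenzene-1,4-diol (trimethylhydroquinone)
Product: 2 2,3,5-trimethyl-1,4-phenylene diacetate
Conditions: Ac2O (2.5 equiv), pyridine, DMAP (5 mol %), CH2Cl2, 0 °C to rt
Reagents that add atoms: acetic anhydride, CC(=O)OC(C)=O
Why: Exhaustive O-acetylation (nucleophilic acyl substitution with DMAP catalysis) masks both phenols so that they can be told apart by their steric surroundings in the next step; no stereocentre is involved.

Step 2
Reactants: 2 2,3,5-trimethyl-1,4-phenylene diacetate
Product: 3 4-hydroxy-2,3,6-trimethylphenyl acetate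
Conditions: pyrrolidine (1.05 equiv), THF, 0 °C, argon
Reagents that add atoms: none
Why: Chemoselective aminolysis of an aryl ester should cleave the acetate flanked by H and CH3 while the acetate flanked by two ortho methyl groups stays shielded, which frees exactly the phenol next to the unsubstituted ring carbon; no stereocentre is involved.

Step 3
Reactants: 3 4-hydroxy-2,3,6-trimethylphenyl acetate
Product: 4 4-hydroxy-3-iodo-2,5,6-trimethylphenyl acetate
Conditions: NIS (1.05 equiv), TsOH·H2O (10 mol %), MeCN, 0 °C to rt, dark
Reagents that add atoms: N-iodosuccinimide, O=C1CCC(=O)N1I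
Why: Electrophilic aromatic iodination, directed by the free hydroxyl group to the only unsubstituted ring position (ortho to OH), installs the handle for oxidative addition; no stereocentre is involved.

Step 4
Reactants: 4 4-hydroxy-3-iodo-2,5,6-trimethylphenyl acetate; 5 3-methylpenta-1,4-diene
Product: 6 (2S)-2-ethenyl-2,5,7,8-tetramethyl-3,4-dihydro-2H-chromen-6-yl acetate
Conditions: Pd2(dba)3·CHCl3 (2.5 mol %), trans-N,N'-bis(2-diphenylphosphinobenzoyl)cyclohexane-1,2-diamine (7.5 mol %, enantiomer giving the (2S)-vinylchroman), 5 (4 equiv), KOAc (2 equiv), AcOH (1 equiv), 1,4-dioxane/DMA (4:1), 70 °C, sealed tube, argon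
Reagents that add atoms: none
Why: Proposed new method: zerovalent palladium inserts into the C–I bond of 4, the aryl group adds to the terminal carbon of one vinyl group of 5 (C4–C4a bond), β-hydride elimination of the doubly allylic hydrogen and re-addition of the palladium hydride move the metal to the methyl-bearing carbon as a 1,1-disubstituted π-allyl complex, and the ortho phenol attacks its fully substituted terminus (O1–C2 bond) with release of the catalyst. The closest known reaction types are the racemic palladium-catalysed heteroannulation of 1,4-dienes by o-iodophenols (arylpalladation, palladium migration, allylic displacement) and the enantioselective Tsuji–Trost cyclisation of phenols onto the same kind of methyl-substituted π-allyl terminus, which gives 2-methyl-2-vinylchromans; the proposal merges the two in one catalytic cycle. The dihydropyran ring closes by 6-exo attack of the phenol oxygen on the π-allyl unit, the alternative closure at the CH2 terminus (8-membered ring) being out of reach. The only new stereocentre, C2, is set by the C2-symmetric chiral diphosphine on palladium, which selects one face of the equilibrating π-allyl complexes; the acetate/acetic acid buffer keeps the nucleophile as the neutral phenol so that π–σ–π equilibration should outrun ring closure. Regioselectivity of the arylation is secured by the two equivalent monosubstituted vinyl groups of 5 (the stereocentre created on insertion is erased by the chain walk), and chemoselectivity by the single iodide and single free phenol of 4, the other oxygen being masked as the hindered acetate.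

Step 5
Reactants: 7 (2S)-3-bromo-2-methylpropan-1-ol
Product: 8 (2S)-1-bromo-3-chloro-2-methylpropane
Conditions: PPh3 (1.1 equiv), NCS (1.1 equiv), CH2Cl2, 0 °C to rt
Reagents that add atoms: N-chlorosuccinimide, O=C1CCC(=O)N1Cl
Why: Appel-type chlorination (SN2 displacement on the alkoxyphosphonium ion at the primary carbon) turns the alcohol into a chloride that should survive two copper-catalysed couplings; the stereocentre is not touched.

Step 6
Reactants: 9 (6R)-8-bromo-2,6-dimethyloct-2-ene [(R)-citronellyl bromide]; 8 (2S)-1-bromo-3-chloro-2-methylpropane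
Product: 11 (2R,6S)-1-chloro-2,6,10-trimethylundec-9-ene, via (R)-citronellylmagnesium bromide 10 (not isolated)
Conditions: 9, Mg turnings, THF, 40 °C; then 8 (0.9 equiv), Li2CuCl4 (3 mol %), NMP (4 equiv), THF, 0 °C to rt
Reagents that add atoms: none
Why: Grignard formation and copper-catalysed alkyl–alkyl cross-coupling at the C–Br bond (which reacts far faster than C–Cl) join the two chiral-pool fragments, both stereocentres being carried in unchanged from 9 and 8 (the descriptors change only through CIP priorities).

Step 7
Reactants: 11 (2R,6S)-1-chloro-2,6,10-trimethylundec-9-ene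
Product: 13 (4S,8R)-9-chloro-4,8-dimethylnonan-1-ol, via secondary ozonide 12 (not isolated)
Conditions: O3, CH2Cl2, −78 °C; then NaBH4 (3 equiv), MeOH, −78 °C to rt
Reagents that add atoms: ozone, [O-][O+]=O
Why: Ozonolysis of the only C=C bond with reductive work-up (hydride reduction of the ozonide) excises the isopropylidene carbon and leaves a primary alcohol at C11', the alkyl chloride and both stereocentres being inert.

Step 8
Reactants: 13 (4S,8R)-9-chloro-4,8-dimethylnonan-1-ol
Product: 14 (4S,8R)-9-chloro-4,8-dimethylnonyl 4-methylbenzenesulfonate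
Conditions: TsCl (1.2 equiv), Et3N, DMAP (5 mol %), CH2Cl2, 0 °C
Reagents that add atoms: p-toluenesulfonyl chloride, Cc1ccc(cc1)S(=O)(=O)Cl
Why: Sulfonylation of the primary alcohol (tosylation) creates a leaving group far more reactive towards organocopper species than the β-branched primary chloride; no stereocentre is affected.

Step 9
Reactants: 14 (4S,8R)-9-chloro-4,8-dimethylnonyl 4-methylbenzenesulfonate; 15 prop-1-en-2-ylmagnesium bromide
Product: 16 (2R,6S)-1-chloro-2,6,10-trimethylundec-10-ene
Conditions: 15 (2.5 equiv, THF solution), Li2CuCl4 (5 mol %), THF, −20 °C to rt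
Reagents that add atoms: none
Why: Copper-catalysed coupling of an alkenyl Grignard reagent with a primary tosylate installs the terminal isopropenyl group as a complete unit after the last oxidative operation of the route, the chloride and both stereocentres staying untouched.

Step 10
Reactants: 16 (2R,6S)-1-chloro-2,6,10-trimethylundec-10-ene
Product: 17 (2R,6S)-1-iodo-2,6,10-trimethylundec-10-ene
Conditions: NaI (5 equiv), butan-2-one, reflux
Reagents that add atoms: sodium iodide, [Na+].[I-]
Why: Finkelstein halide exchange (SN2 at the primary carbon, driven by precipitation of NaCl) gives the iodide needed for oxidative addition; the neighbouring stereocentre is not the reacting carbon.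

Step 11
Reactants: 6 (2S)-2-ethenyl-2,5,7,8-tetramethyl-3,4-dihydro-2H-chromen-6-yl acetate; 17 (2R,6S)-1-iodo-2,6,10-trimethylundec-10-ene
Product: 19 (2R)-2,5,7,8-tetramethyl-2-[(4R,8S)-4,8,12-trimethyltridec-12-en-1-yl]-3,4-dihydro-2H-chromen-6-yl acetate, via B-alkyl-9-BBN adduct 18 (not isolated)
Conditions: 9-BBN dimer (0.48 equiv), THF, 0 °C to rt; then 17 (0.85 equiv), Pd(PPh3)4 (5 mol %), K3PO4·H2O (3 equiv), 1,4-dioxane, 60 °C, argon
Reagents that add atoms: none
Why: Anti-Markovnikov hydroboration of the vinyl group (boron to the terminal carbon, steered by the quaternary C2) followed by B-alkyl Suzuki–Miyaura alkyl–alkyl coupling with the primary iodide forms the C2'–C3' bond and unites the two halves; no new stereocentre is formed, the three existing ones are remote from the reacting carbons, and a slight deficit of 9-BBN keeps the isopropenyl group of 17 away from B–H.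

Step 12
Reactants: 19 (2R)-2,5,7,8-tetramethyl-2-[(4R,8S)-4,8,12-trimethyltridec-12-en-1-yl]-3,4-dihydro-2H-chromen-6-yl acetate
Product: 20 (2R)-2,5,7,8-tetramethyl-2-[(4R,8S)-4,8,12-trimethyltridec-12-en-1-yl]-3,4-dihydro-2H-chromen-6-ol (target)
Conditions: KOH (3 equiv), degassed EtOH/H2O, 50 °C, argon; then aq. NH4Cl
Reagents that add atoms: none
Why: Base-mediated hydrolysis of the hindered aryl acetate (saponification) under oxygen-free conditions should release the chromanol without touching the base-stable isopropenyl group or any stereocentre.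

**Compound list**

1 | 2,3,5-trimethylbenzene-1,4-diol (trimethylhydroquinone) | Cc1cc(O)c(C)c(C)c1O | starting material
2 | 2,3,5-trimethyl-1,4-phenylene diacetate | CC(=O)Oc1cc(C)c(OC(C)=O)c(C)c1C | intermediate
3 | 4-hydroxy-2,3,6-trimethylphenyl acetate | CC(=O)Oc1c(C)c(C)c(O)cc1C | intermediate
4 | 4-hydroxy-3-iodo-2,5,6-trimethylphenyl acetate | CC(=O)Oc1c(C)c(C)c(O)c(I)c1C | intermediate
5 | 3-methylpenta-1,4-diene | C=CC(C)C=C | starting material
6 | (2S)-2-ethenyl-2,5,7,8-tetramethyl-3,4-dihydro-2H-chromen-6-yl acetate | C=C[C@]1(C)CCc2c(C)c(OC(C)=O)c(C)c(C)c2O1 | intermediate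
7 | (2S)-3-bromo-2-methylpropan-1-ol | OC[C@H](C)CBr | starting material
8 | (2S)-1-bromo-3-chloro-2-methylpropane | ClC[C@H](C)CBr | intermediate
9 | (6R)-8-bromo-2,6-dimethyloct-2-ene [(R)-citronellyl bromide] | BrCC[C@H](C)CCC=C(C)C | starting material
10 | [(3R)-3,7-dimethyloct-6-en-1-yl]magnesium bromide | Br[Mg]CC[C@H](C)CCC=C(C)C | intermediate
11 | (2R,6S)-1-chloro-2,6,10-trimethylundec-9-ene | ClC[C@H](C)CCC[C@H](C)CCC=C(C)C | intermediate
12 | 3-[(3S,7R)-8-chloro-3,7-dimethyloctyl]-5,5-dimethyl-1,2,4-trioxolane | ClC[C@H](C)CCC[C@H](C)CCC1OOC(C)(C)O1 | intermediate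
13 | (4S,8R)-9-chloro-4,8-dimethylnonan-1-ol | ClC[C@H](C)CCC[C@H](C)CCCO | intermediate
14 | (4S,8R)-9-chloro-4,8-dimethylnonyl 4-methylbenzenesulfonate | ClC[C@H](C)CCC[C@H](C)CCCOS(=O)(=O)c1ccc(C)cc1 | intermediate
15 | prop-1-en-2-ylmagnesium bromide (isopropenylmagnesium bromide) | C=C(C)[Mg]Br | starting material
16 | (2R,6S)-1-chloro-2,6,10-trimethylundec-10-ene | ClC[C@H](C)CCC[C@H](C)CCCC(C)=C | intermediate
17 | (2R,6S)-1-iodo-2,6,10-trimethylundec-10-ene | IC[C@H](C)CCC[C@H](C)CCCC(C)=C | intermediate
18 | (2R)-2-[2-(9-borabicyclo[3.3.1]nonan-9-yl)ethyl]-2,5,7,8-tetramethyl-3,4-dihydro-2H-chromen-6-yl acetate | B1(CC[C@]2(C)CCc3c(C)c(OC(C)=O)c(C)c(C)c3O2)C2CCCC1CCC2 | intermediate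
19 | (2R)-2,5,7,8-tetramethyl-2-[(4R,8S)-4,8,12-trimethyltridec-12-en-1-yl]-3,4-dihydro-2H-chromen-6-yl acetate | C=C(C)CCC[C@@H](C)CCC[C@@H](C)CCC[C@]1(C)CCc2c(C)c(OC(C)=O)c(C)c(C)c2O1 | intermediate
20 | (2R)-2,5,7,8-tetramethyl-2-[(4R,8S)-4,8,12-trimethyltridec-12-en-1-yl]-3,4-dihydro-2H-chromen-6-ol | C=C(C)CCC[C@@H](C)CCC[C@@H](C)CCC[C@]1(C)CCc2c(C)c(O)c(C)c(C)c2O1 | target

**Step count and risks**

Total step count: 12. Longest linear sequence: 8 steps (steps 5 to 12, from 7 to 20); the aromatic branch is 6 steps (steps 1 to 4, 11, 12).

Steps most likely to fail: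

1. Step 4. Arylpalladation may be slow with the chelating diphosphine, hydride re-addition may go to the other diene terminus (five-membered ring), and above all ring closure may be faster than equilibration of the diastereomeric π-allyl complexes, so that enantiofacial selection is poor. The fallback separates ring construction from stereocontrol and uses known chemistry. Setting out from 4, the heteroannulation with 5 is run under the ligand-free conditions established for 1,4-dienes and o-iodophenols (Pd(OAc)2, n-Bu4NCl, Na2CO3, DMF, 80 °C) to give racemic 2-ethenyl-2,5,7,8-tetramethyl-3,4-dihydro-2H-chromen-6-yl acetate F1. This is resolved by preparative supercritical-fluid chromatography on a cellulose tris(3,5-dimethylphenylcarbamate) phase. The unwanted (2R)-2-ethenyl-2,5,7,8-tetramethyl-3,4-dihydro-2H-chromen-6-yl acetate F2 is set aside, and the (2S)-enantiomer is 6, where the route is rejoined.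

2. Step 11. Oxidative addition of the β-branched primary iodide may be slow, and the alkylpalladium formed can lose its tertiary β-hydrogen, giving alkene and reduced by-products instead of coupling. The fallback reverses the polarity, with the unbranched chroman side as the electrophile. Setting out from 6, hydroboration to 18 as before and oxidation with NaBO3·4H2O give (2S)-2-(2-hydroxyethyl)-2,5,7,8-tetramethyl-3,4-dihydro-2H-chromen-6-yl acetate F3. Tosylation (TsCl, Et3N, DMAP, CH2Cl2) gives 2-[(2S)-6-acetoxy-2,5,7,8-tetramethyl-3,4-dihydro-2H-chromen-2-yl]ethyl 4-methylbenzenesulfonate F4. Separately, 17 is treated with zinc dust (activated with iodine, DMA, 50 °C) to give [(2R,6S)-2,6,10-trimethylundec-10-en-1-yl]zinc iodide F5. Negishi alkyl–alkyl coupling of F4 with F5 (Pd2(dba)3, tricyclopentylphosphine, N-methylimidazole, THF/NMP, 80 °C), a method established for unactivated primary tosylates and ester-bearing partners, should give 19, where the route is rejoined.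

3. Step 6. Displacement at the β-branched bromide 8 may be sluggish, so homocoupling of the Grignard reagent and halogen–magnesium exchange can take over. The fallback exchanges the roles: the branched fragment becomes the nucleophile and unbranched 9 the electrophile. Setting out from 7, protection (3,4-dihydro-2H-pyran, PPTS, CH2Cl2) gives 2-{[(2S)-3-bromo-2-methylpropyl]oxy}oxane F6. Magnesium in THF converts it into {(2S)-2-methyl-3-[(oxan-2-yl)oxy]propyl}magnesium bromide F7. Copper-catalysed coupling with 9 (Li2CuCl4, THF, 0 °C) gives 2-{[(2R,6S)-2,6,10-trimethylundec-9-en-1-yl]oxy}oxane F8. Acetal cleavage (PPTS, MeOH, 40 °C) gives (2R,6S)-2,6,10-trimethylundec-9-en-1-ol F9, and chlorination as in step 5 (PPh3, NCS, CH2Cl2) returns to the route at 11.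

Further compounds
F1 | step 4 | racemic 2-ethenyl-2,5,7,8-tetramethyl-3,4-dihydro-2H-chromen-6-yl acetate | C=CC1(C)CCc2c(C)c(OC(C)=O)c(C)c(C)c2O1
F2 | step 4 | (2R)-2-ethenyl-2,5,7,8-tetramethyl-3,4-dihydro-2H-chromen-6-yl acetate | C=C[C@@]1(C)CCc2c(C)c(OC(C)=O)c(C)c(C)c2O1
F3 | step 11 | (2S)-2-(2-hydroxyethyl)-2,5,7,8-tetramethyl-3,4-dihydro-2H-chromen-6-yl acetate | OCC[C@]1(C)CCc2c(C)c(OC(C)=O)c(C)c(C)c2O1
F4 | step 11 | 2-[(2S)-6-acetoxy-2,5,7,8-tetramethyl-3,4-dihydro-2H-chromen-2-yl]ethyl 4-methylbenzenesulfonate | Cc1ccc(cc1)S(=O)(=O)OCC[C@]1(C)CCc2c(C)c(OC(C)=O)c(C)c(C)c2O1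
F5 | step 11 | [(2R,6S)-2,6,10-trimethylundec-10-en-1-yl]zinc iodide | I[Zn]C[C@H](C)CCC[C@H](C)CCCC(C)=C
F6 | step 6 | 2-{[(2S)-3-bromo-2-methylpropyl]oxy}oxane | C1CCCC(O1)OC[C@H](C)CBr
F7 | step 6 | {(2S)-2-methyl-3-[(oxan-2-yl)oxy]propyl}magnesium bromide | C1CCCC(O1)OC[C@H](C)C[Mg]Br
F8 | step 6 | 2-{[(2R,6S)-2,6,10-trimethylundec-9-en-1-yl]oxy}oxane | C1CCCC(O1)OC[C@H](C)CCC[C@H](C)CCC=C(C)C
F9 | step 6 | (2R,6S)-2,6,10-trimethylundec-9-en-1-ol | OC[C@H](C)CCC[C@H](C)CCC=C(C)C
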